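**Assumption:** the target has no stereocentres (the prenyl alkene carries two identical methyls), so no enantioselective step is needed. All three free phenols (C5-OH, C7-OH, 5'-OH) are carried as MOM ethers and released together in the last step.

## Retrosynthetic overview
- The target comes from global MOM cleavage of a tri-MOM flavone.
- The pyranone ring is formed in one radical oxidative annulation. An aroyl radical from 2-hydroxy-4,6-bis(MOM-oxy)benzaldehyde adds to an aryl–prenyl alkyne, which forms the C3–C4 bond. The α-aryl vinyl radical is then trapped by the phenol O to close O1–C2.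
- The alkyne comes from Sonogashira coupling of an aryl iodide with prenylacetylene, which is made from acetylide and prenyl bromide.
- Both aromatic rings are built from resorcinol before the annulation. Ring A: bis-MOM protection, Ir-catalysed meta C–H borylation/oxidation, then ortho-formylation. Ring B: dimethylation, Vilsmeier formylation, Dakin oxidation, MOM protection, then iodination.

## Forward route

**Step 1**
Reactants: 1 resorcinol
Product: 2 1,3-bis(methoxymethoxy)benzene
Conditions: MOMCl, i-Pr2NEt, CH2Cl2, 0 °C → rt
Reagents that add atoms: MOMCl (ClCOC)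
Why: Williamson-type O-alkylation protects both phenols as base-stable, bulky MOM ethers, which suits the next C–H borylation. No stereocentre.

**Step 2**
Reactants: 2
Product: 3 3,5-bis(methoxymethoxy)phenol
Conditions: (i) B2pin2, [Ir(cod)OMe]2, dtbpy, THF, 80 °C; (ii) same pot, NaBO3·4H2O, THF/H2O, rt
Reagents that add atoms: sodium perborate as the H2O2 source (OO); it supplies the new phenol oxygen
Why: Hartwig–Miyaura Ir-catalysed borylation is sterically controlled. It occurs at C5, meta to both MOM-oxy groups, and oxidative C–B cleavage gives the 1,3,5-trioxygenated (phloroglucinol) pattern. No stereocentre.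

**Step 3**
Reactants: 3
Product: 4 2-hydroxy-4,6-bis(methoxymethoxy)benzaldehyde
Conditions: MgCl2, Et3N, (CH2O)n, MeCN, reflux
Reagents that add atoms: paraformaldehyde (C=O)
Why: Casnati–Skattebøl ortho-formylation proceeds through the Mg phenoxide. It is mildly basic, so the MOM groups survive. C2 and C6 are equivalent, so there is one regioisomer. No stereocentre.

**Step 4**
Reactants: 1 resorcinol
Product: 5 1,3-dimethoxybenzene
Conditions: Me2SO4, K2CO3, acetone, reflux
Reagents that add atoms: dimethyl sulfate (COS(=O)(=O)OC)
Why: Double O-methylation. No stereocentre.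

**Step 5**
Reactants: 5
Product: 6 2,4-dimethoxybenzaldehyde
Conditions: POCl3, DMF, 0 → 60 °C; then aq. NaOAc
Reagents that add atoms: DMF (CN(C)C=O), which supplies the CHO
Why: Vilsmeier–Haack formylation occurs at C4, which is ortho to one OMe and para to the other. No stereocentre.

**Step 6**
Reactants: 6
Product: 7 2,4-dimethoxyphenol
Conditions: (i) mCPBA, CH2Cl2, 0 °C → rt; (ii) K2CO3, MeOH, rt
Reagents that add atoms: mCPBA (OOC(=O)c1cccc(Cl)c1), which supplies the O
Why: Dakin-type Baeyer–Villiger oxidation. The electron-rich aryl group migrates to give the aryl formate, and methanolysis releases the phenol. This installs the 5'-oxygen. No stereocentre.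

**Step 7**
Reactants: 7
Product: 8 1-(methoxymethoxy)-2,4-dimethoxybenzene
Conditions: MOMCl, i-Pr2NEt, CH2Cl2, 0 °C → rt
Reagents that add atoms: MOMCl (ClCOC)
Why: MOM protection of the future 5'-OH. No stereocentre.

**Step 8**
Reactants: 8
Product: 9 1-iodo-5-(methoxymethoxy)-2,4-dimethoxybenzene
Conditions: NIS, MeCN, 0 °C → rt, dark
Reagents that add atoms: N-iodosuccinimide (O=C1CCC(=O)N1I)
Why: Electrophilic iodination goes to the position para to the 2-OMe and ortho to the 4-OMe, as in 1,2,4-trialkoxybenzenes. This gives the 2',4'-dimethoxy-5'-MOM-oxy pattern with iodine at C1'. No stereocentre.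

**Step 9**
Reactants: 10 prenyl bromide (1-bromo-3-methylbut-2-ene) and 11 lithium acetylide–ethylenediamine complex
Product: 12 prenylacetylene (5-methylhex-4-en-1-yne)
Conditions: DMSO, 0 °C → rt; isolate by careful distillation (volatile)
Reagents that add atoms: none (both partners are reactants)
Why: SN2 alkylation of the acetylide at the primary allylic carbon keeps the normal prenyl connectivity. No stereocentre.

**Step 10**
Reactants: 9 and 12
Product: 13 1-(5-MOM-oxy-2,4-dimethoxyphenyl)-5-methylhex-4-en-1-yne
Conditions: Pd(PPh3)2Cl2 (3 mol%), CuI (5 mol%), Et3N/THF, 50 °C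
Reagents that add atoms: none
Why: Sonogashira coupling joins the aryl iodide to the terminal alkyne and leaves the trisubstituted alkene untouched. No stereocentre.

**Step 11**
Reactants: 4 (2 equiv) and 13 (1 equiv)
Product: 14 5,7-bis(MOM-oxy)-2-(5-MOM-oxy-2,4-dimethoxyphenyl)-3-prenylchromen-4-one
Conditions: Cu(OAc)2 (20 mol%), TBHP (3 equiv), MeCN, 80 °C
Reagents that add atoms: none (TBHP is only the oxidant; the ring oxygen comes from the phenol of 4)
Why: Proposed new method: oxidative aroyl-radical annulation of an alkyne. The closest known reactions are radical acylation of aryl alkynes and Cu-mediated radical-to-C–O cyclisation of vinyl radicals with phenols.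
- t-BuO•/t-BuOO• abstracts the aldehyde H of 4 to give the aroyl radical.
- The aroyl radical adds to the alkyne carbon remote from the aryl group. This forms the C3–C4 bond, places the prenyl-bearing carbon at C3, and gives the linear α-(2,4-dialkoxyaryl) vinyl radical.
- Cu(II) captures the vinyl radical, and C–O reductive elimination with the ortho phenol closes the six-membered pyranone (O1–C2).
- No stereocentre is created.

**Step 12**
Reactants: 14
Product: 15 Artoindonesianin R
Conditions: 3 M aq. HCl, MeOH/THF, 45 °C, 4 h
Reagents that add atoms: none
Why: Acid hydrolysis of the three aryl MOM acetals gives the 5-OH (chelated to C4=O), the 7-OH and the 5'-OH. The aryl methyl ethers, the flavone core and the prenyl group are unchanged. No stereocentre.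

## Compound list
1 | resorcinol | Oc1cccc(O)c1 | starting material
2 | 1,3-bis(methoxymethoxy)benzene | COCOc1cccc(OCOC)c1 | intermediate
3 | 3,5-bis(methoxymethoxy)phenol | COCOc1cc(O)cc(OCOC)c1 | intermediate
4 | 2-hydroxy-4,6-bis(methoxymethoxy)benzaldehyde | COCOc1cc(OCOC)c(C=O)c(O)c1 | intermediate
5 | 1,3-dimethoxybenzene | COc1cccc(OC)c1 | intermediate
6 | 2,4-dimethoxybenzaldehyde | COc1ccc(C=O)c(OC)c1 | intermediate
7 | 2,4-dimethoxyphenol | COc1ccc(O)c(OC)c1 | intermediate
8 | 1-(methoxymethoxy)-2,4-dimethoxybenzene | COCOc1ccc(OC)cc1OC | intermediate
9 | 1-iodo-5-(methoxymethoxy)-2,4-dimethoxybenzene | COCOc1cc(I)c(OC)cc1OC | intermediate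
10 | prenyl bromide | CC(C)=CCBr | starting material
11 | lithium acetylide–ethylenediamine complex | [Li]C#C.NCCN | starting material
12 | prenylacetylene (5-methylhex-4-en-1-yne) | C#CCC=C(C)C | intermediate
13 | 1-(5-MOM-oxy-2,4-dimethoxyphenyl)-5-methylhex-4-en-1-yne | COCOc1cc(C#CCC=C(C)C)c(OC)cc1OC | intermediate
14 | tri-MOM-protected flavone | COCOc1cc(OCOC)c2c(c1)oc(-c1cc(OCOC)c(OC)cc1OC)c(CC=C(C)C)c2=O | intermediate
15 | Artoindonesianin R | COc1cc(OC)c(-c2oc3cc(O)cc(O)c3c(=O)c2CC=C(C)C)cc1O | target

## Totals
- Total steps: 12.
- Longest linear sequence: 8 (resorcinol → 5 → 6 → 7 → 8 → 9 → 13 → 14 → 15).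

## Three steps most likely to fail
1. **Step 11 (radical annulation).** The acyl radical is polarity-mismatched with an electron-rich alkyne. The prenyl alkene and the MOM C–H bonds are also open to competing HAT, and the reaction could stop at the open-chain α-prenyl chalcone.
   - Fallback (new approach): Pd-catalysed carbonylative annulation of alkyne 13 with 2-iodo-3,5-bis(MOM-oxy)phenol (from 3 by ortho-iodination) under CO.
2. **Step 9 (prenylacetylene).** Alkylation may give some SN2' product, and the volatile enyne is hard to handle.
   - Fallback: Sonogashira of 9 with TMS-acetylene, desilylation, then Cu-catalysed (CuI/K2CO3) alkylation of the terminal arylalkyne with prenyl bromide.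
3. **Step 12 (MOM removal).** Aqueous HCl could add to the prenyl alkene or cause other acid side reactions.
   - Fallback: use allyl ethers in place of MOM in Steps 1 and 7, and remove them in the last step with Pd(PPh3)4/K2CO3/MeOH under neutral conditions.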